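**Retrosynthetic overview**

1. Feature: ring A is a1 C-OMe, a2 C-H, a3 C-OH, a4 C-CH2Ar, a5 C-CH2CH2-ring B, a6 C-CH2Ar (Ar = 4-hydroxyphenyl). Its oxygens sit on the alternate carbons a1 and a3, and a5 and the benzylic carbon on a4 continue the alternation, so these four carbons are read as the carbonyls of a linear nonane-1,3,5,7-tetraone.
2. End game (retro): remove four O-benzyl groups, return a4-CH2Ar to a4-C(=O)Ar, and return a1-OMe to a1-OH. The hydrogen bond from a3-OH to the aroyl group distinguishes the two hydroxyls.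
3. Key disconnection a4-a5: the 4-aroylresorcinol unfolds by retro-aldol condensation to the tetraketone. Ring A is the only ring that is built; all other rings are bought.
4. The chain is cut at a5-a6 (1,3,5-triketone trianion + ring B Weinreb amide), at a1-a2 (1-arylbutane-1,3-dione dianion + 3-arylpropanoic Weinreb amide) and at a3-a4 (Claisen condensation with ethyl acetate).
5. Ring B amide: aryl Grignard addition to 2-benzyloxy-4-bromobenzaldehyde, ionic reduction, Heck reaction with N-methoxy-N-methylacrylamide, then C=C hydrogenation.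

Key step: step 10

Assumption: the three O-benzyl building blocks and N-methoxy-N-methylacrylamide are taken as catalogue items. Each is otherwise one routine step from the parent phenol or from acryloyl chloride.

Remark: all β-polycarbonyl compounds are drawn as all-keto tautomers although they are largely enolised. The target is achiral.

**Step 1**
Reactants: 1 4'-(benzyloxy)acetophenone; 2 ethyl acetate
Product: 3 1-[4-(benzyloxy)phenyl]butane-1,3-dione
Conditions: NaH (2.2 equiv), EtOAc (4 equiv), THF, reflux; 1 M HCl, 0 °C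
Reagents that add atoms: none
Why: Crossed Claisen condensation in which the acetophenone enolate (future a4) is acylated by ethyl acetate (future a3 and a2), and deprotonation of the β-diketone pulls the equilibrium over.

**Step 2**
Reactants: 4 3-[4-(benzyloxy)phenyl]propanoic acid
Product: 6 3-[4-(benzyloxy)phenyl]-N-methoxy-N-methylpropanamide, via acyl imidazolide 5 (not isolated)
Conditions: 1,1'-carbonyldiimidazole (1.1 equiv), CH2Cl2, rt; then MeNHOMe·HCl (1.2 equiv), rt
Reagents that add atoms: N,O-dimethylhydroxylamine hydrochloride, CNOC.Cl; 1,1'-carbonyldiimidazole, O=C(n1ccnc1)n1ccnc1 (its imidazolyl group is kept only in 5)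
Why: Carboxyl activation as the acyl imidazolide followed by aminolysis (Weinreb amide formation), to which the aryl benzyl ether is inert.

**Step 3**
Reactants: 3 1-[4-(benzyloxy)phenyl]butane-1,3-dione; 6 3-[4-(benzyloxy)phenyl]-N-methoxy-N-methylpropanamide
Product: 8 1,7-bis[4-(benzyloxy)phenyl]heptane-1,3,5-trione, via dilithio dianion 7 (not isolated)
Conditions: 3 (1.1 equiv), LiN(iPr)2 (2.2 equiv), THF, 0 °C; then 6 (1.0 equiv), −78 → 0 °C; AcOH, −78 °C
Reagents that add atoms: LiN(iPr)2, [Li+].CC(C)[N-]C(C)C (lithium is kept only in 7)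
Why: Terminal (γ) acylation of a β-diketone dianion at its last-formed, most basic carbon a2; the Weinreb amide holds the adduct as a lithium chelate until the quench, so the more acidic triketone cannot consume dianion and no second addition occurs.

**Step 4**
Reactants: 9 4-bromo-2-hydroxybenzaldehyde
Product: 10 2-(benzyloxy)-4-bromobenzaldehyde
Conditions: BnBr (1.1 equiv), K2CO3, DMF, rt
Reagents that add atoms: benzyl bromide, BrCc1ccccc1
Why: Williamson ether synthesis on an acidic ortho-formyl phenol; aldehyde and aryl bromide are untouched by carbonate.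

**Step 5**
Reactants: 10 2-(benzyloxy)-4-bromobenzaldehyde; 11 1-(benzyloxy)-4-bromobenzene
Product: 13 (±)-[2-(benzyloxy)-4-bromophenyl][4-(benzyloxy)phenyl]methanol, via aryl Grignard reagent 12 (not isolated)
Conditions: 11, Mg, THF, 40 °C; then 10, THF, 0 °C; sat. aq NH4Cl
Reagents that add atoms: magnesium, [Mg] (kept only in 12)
Why: Grignard addition to the aldehyde is much faster at 0 °C than bromine-magnesium exchange on 10; the carbinol centre forms as a racemate and is removed in step 6.

**Step 6**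
Reactants: 13 (±)-[2-(benzyloxy)-4-bromophenyl][4-(benzyloxy)phenyl]methanol
Product: 14 2-(benzyloxy)-1-[4-(benzyloxy)benzyl]-4-bromobenzene
Conditions: Et3SiH (3 equiv), CF3CO2H (5 equiv), CH2Cl2, 0 °C
Reagents that add atoms: none
Why: Ionic hydrogenation in which the benzhydrol ionises readily to a cation stabilised by an ortho and a para alkoxy group, and the silane traps it faster than any Friedel-Crafts pathway.

**Step 7**
Reactants: 14 2-(benzyloxy)-1-[4-(benzyloxy)benzyl]-4-bromobenzene; 15 N-methoxy-N-methylacrylamide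
Product: 16 (E)-3-{3-(benzyloxy)-4-[4-(benzyloxy)benzyl]phenyl}-N-methoxy-N-methylprop-2-enamide
Conditions: Pd(OAc)2 (5 mol %), P(o-tol)3 (10 mol %), Et3N, DMF, 100 °C
Reagents that add atoms: none
Why: Heck reaction: oxidative addition of the aryl bromide to zerovalent palladium, syn insertion at the unsubstituted acrylamide terminus and syn β-hydride elimination should give the E alkene.

**Step 8**
Reactants: 16 (E)-3-{3-(benzyloxy)-4-[4-(benzyloxy)benzyl]phenyl}-N-methoxy-N-methylprop-2-enamide
Product: 17 3-{3-(benzyloxy)-4-[4-(benzyloxy)benzyl]phenyl}-N-methoxy-N-methylpropanamide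
Conditions: H2 (3 atm), RhCl(PPh3)3 (5 mol %), toluene/EtOH, 40 °C
Reagents that add atoms: none
Why: Homogeneous hydrogenation with RhCl(PPh3)3 saturates the disubstituted conjugated C=C and, unlike Pd/C, has no hydrogenolysis activity toward aryl benzyl ethers or the N-O bond.

**Step 9**
Reactants: 8 1,7-bis[4-(benzyloxy)phenyl]heptane-1,3,5-trione; 17 3-{3-(benzyloxy)-4-[4-(benzyloxy)benzyl]phenyl}-N-methoxy-N-methylpropanamide
Product: 19 (±)-1-[4-(benzyloxy)phenyl]-6-[4-(benzyloxy)benzyl]-9-{3-(benzyloxy)-4-[4-(benzyloxy)benzyl]phenyl}nonane-1,3,5,7-tetraone, via trilithio trianion 18 (not isolated)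
Conditions: 8 (1.1 equiv), LiN(iPr)2 (3.3 equiv), THF, 0 °C; then 17 (1.0 equiv), −78 → −20 °C; AcOH/THF, −78 °C; cold neutral work-up, used without chromatography
Reagents that add atoms: LiN(iPr)2, [Li+].CC(C)[N-]C(C)C (lithium is kept only in 18)
Why: Terminal acylation of a 1,3,5-triketone trianion, in which the third deprotonation can only occur at C6 (a6, the other chain end being aryl) and this least stabilised carbanion attacks the Weinreb amide; the amide has less acidic α-hydrogens than an ester and releases the tetraketone only on the cold quench, and the a6 centre forms racemic, is labile and disappears in step 10.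

**Step 10**
Reactants: 19 (±)-1-[4-(benzyloxy)phenyl]-6-[4-(benzyloxy)benzyl]-9-{3-(benzyloxy)-4-[4-(benzyloxy)benzyl]phenyl}nonane-1,3,5,7-tetraone
Product: 21 {3-[4-(benzyloxy)benzyl]-2-(2-{3-(benzyloxy)-4-[4-(benzyloxy)benzyl]phenyl}ethyl)-4,6-dihydroxyphenyl}[4-(benzyloxy)phenyl]methanone, via aldol carbinol 20 (not isolated)
Conditions: Et3N (3 equiv), CH2Cl2, 0 °C → rt; then wash with 1 M HCl
Reagents that add atoms: none
Why: Et3N ionises only the doubly activated C-H acids, and the a4 enolate (between the aroyl and a3 carbonyls) adds to the a5 ketone to give carbinol 20, which loses water by E1cB through its still acidic a4-H and then enolises at a1 and a3 to the arene, the one irreversible event in the manifold. The closest known reaction type is the base-induced aldol cyclisation and aromatisation of 1,3,5,7-tetraketones to acylresorcinols, the laboratory copy of polyketide folding. Ring A closes in a 6-(enolexo)-exo-trig mode and forms the bond a4-a5. No stereocentre is kept, because the labile centre a6 of 19 and the three centres of 20 all become sp2 carbons of ring A. The step must select one fold out of three six-ring aldols plus O-cyclisation: a6 onto the aroyl carbon gives a quaternary carbon that cannot dehydrate to an arene and reverts by retro-aldol, the CH2 next to a5 is only singly activated and is not ionised by an amine, a2 reaches only four-membered rings, and hemiketals reopen as long as no acid is present. a5 is the best acceptor because it is a dialkyl ketone without aryl conjugation and the a6 branch keeps the a5/a1 diketone largely in the keto form, while a non-nucleophilic base in an aprotic solvent leaves no route for retro-Claisen cleavage.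

**Step 11**
Reactants: 21 {3-[4-(benzyloxy)benzyl]-2-(2-{3-(benzyloxy)-4-[4-(benzyloxy)benzyl]phenyl}ethyl)-4,6-dihydroxyphenyl}[4-(benzyloxy)phenyl]methanone
Product: 22 {3-[4-(benzyloxy)benzyl]-2-(2-{3-(benzyloxy)-4-[4-(benzyloxy)benzyl]phenyl}ethyl)-6-hydroxy-4-methoxyphenyl}[4-(benzyloxy)phenyl]methanone
Conditions: MeI (1.1 equiv), K2CO3 (1.2 equiv), acetone, rt → 40 °C
Reagents that add atoms: iodomethane, CI
Why: Williamson-type O-methylation under weak base, where a1-OH (para to the ketone and free) is the more acidic and accessible phenol, while a3-OH is held in a six-membered hydrogen bond to the aroyl oxygen and stays unreacted with one equivalent of MeI.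

**Step 12**
Reactants: 22 {3-[4-(benzyloxy)benzyl]-2-(2-{3-(benzyloxy)-4-[4-(benzyloxy)benzyl]phenyl}ethyl)-6-hydroxy-4-methoxyphenyl}[4-(benzyloxy)phenyl]methanone
Product: 23 2,4-bis[4-(benzyloxy)benzyl]-3-(2-{3-(benzyloxy)-4-[4-(benzyloxy)benzyl]phenyl}ethyl)-5-methoxyphenol
Conditions: Et3SiH (5 equiv), CF3CO2H/CH2Cl2, 0 °C → rt
Reagents that add atoms: none
Why: Ionic hydrogenation of an electron-rich diaryl ketone by protonation, hydride transfer, ionisation of the benzhydrol to a cation stabilised by a3-OH, a1-OMe and the para benzyloxy group, and a second hydride transfer; aryl benzyl ethers tolerate these conditions and excess silane intercepts stray cations.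

**Step 13**
Reactants: 23 2,4-bis[4-(benzyloxy)benzyl]-3-(2-{3-(benzyloxy)-4-[4-(benzyloxy)benzyl]phenyl}ethyl)-5-methoxyphenol
Product: 24 2,4-bis(4-hydroxybenzyl)-3-{2-[3-hydroxy-4-(4-hydroxybenzyl)phenyl]ethyl}-5-methoxyphenol (CNP0207338.0)
Conditions: H2 (1 atm), 10% Pd/C, EtOAc/MeOH, rt
Reagents that add atoms: none
Why: Catalytic hydrogenolysis cleaves the four aryl benzyl ethers, while the diarylmethane C-C bonds, the ethylene bridge and the methyl ether are inert, which should give the achiral target.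

**Compound list**

1 | 4'-(benzyloxy)acetophenone | CC(=O)c1ccc(OCc2ccccc2)cc1 | starting material
2 | ethyl acetate | CCOC(C)=O | starting material
3 | 1-[4-(benzyloxy)phenyl]butane-1,3-dione | CC(=O)CC(=O)c1ccc(OCc2ccccc2)cc1 | intermediate
4 | 3-[4-(benzyloxy)phenyl]propanoic acid | O=C(O)CCc1ccc(OCc2ccccc2)cc1 | starting material
5 | 3-[4-(benzyloxy)phenyl]-1-(imidazol-1-yl)propan-1-one (acyl imidazolide, not isolated) | O=C(CCc1ccc(OCc2ccccc2)cc1)n1ccnc1 | intermediate
6 | 3-[4-(benzyloxy)phenyl]-N-methoxy-N-methylpropanamide | CON(C)C(=O)CCc1ccc(OCc2ccccc2)cc1 | intermediate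
7 | dilithio dianion of 3 (bis-enolate, not isolated) | [Li+].[Li+].C=C([O-])C=C([O-])c1ccc(OCc2ccccc2)cc1 | intermediate
8 | 1,7-bis[4-(benzyloxy)phenyl]heptane-1,3,5-trione | O=C(CCc1ccc(OCc2ccccc2)cc1)CC(=O)CC(=O)c1ccc(OCc2ccccc2)cc1 | intermediate
9 | 4-bromo-2-hydroxybenzaldehyde | O=Cc1ccc(Br)cc1O | starting material
10 | 2-(benzyloxy)-4-bromobenzaldehyde | O=Cc1ccc(Br)cc1OCc1ccccc1 | intermediate
11 | 1-(benzyloxy)-4-bromobenzene | Brc1ccc(OCc2ccccc2)cc1 | starting material
12 | 4-(benzyloxy)phenylmagnesium bromide (not isolated) | Br[Mg]c1ccc(OCc2ccccc2)cc1 | intermediate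
13 | (±)-[2-(benzyloxy)-4-bromophenyl][4-(benzyloxy)phenyl]methanol (racemic) | OC(c1ccc(OCc2ccccc2)cc1)c1ccc(Br)cc1OCc1ccccc1 | intermediate
14 | 2-(benzyloxy)-1-[4-(benzyloxy)benzyl]-4-bromobenzene | Brc1ccc(Cc2ccc(OCc3ccccc3)cc2)c(OCc2ccccc2)c1 | intermediate
15 | N-methoxy-N-methylacrylamide | C=CC(=O)N(C)OC | starting material
16 | (E)-3-{3-(benzyloxy)-4-[4-(benzyloxy)benzyl]phenyl}-N-methoxy-N-methylprop-2-enamide | CON(C)C(=O)/C=C/c1ccc(Cc2ccc(OCc3ccccc3)cc2)c(OCc2ccccc2)c1 | intermediate
17 | 3-{3-(benzyloxy)-4-[4-(benzyloxy)benzyl]phenyl}-N-methoxy-N-methylpropanamide | CON(C)C(=O)CCc1ccc(Cc2ccc(OCc3ccccc3)cc2)c(OCc2ccccc2)c1 | intermediate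
18 | trilithio trianion of 8 (tris-enolate, not isolated) | [Li+].[Li+].[Li+].[O-]C(=CC([O-])=CC([O-])=CCc1ccc(OCc2ccccc2)cc1)c1ccc(OCc2ccccc2)cc1 | intermediate
19 | (±)-1-[4-(benzyloxy)phenyl]-6-[4-(benzyloxy)benzyl]-9-{3-(benzyloxy)-4-[4-(benzyloxy)benzyl]phenyl}nonane-1,3,5,7-tetraone (racemic, labile centre at C6 = a6) | O=C(CCc1ccc(Cc2ccc(OCc3ccccc3)cc2)c(OCc2ccccc2)c1)C(Cc1ccc(OCc2ccccc2)cc1)C(=O)CC(=O)CC(=O)c1ccc(OCc2ccccc2)cc1 | intermediate
20 | 6-[4-(benzyloxy)benzoyl]-4-[4-(benzyloxy)benzyl]-5-(2-{3-(benzyloxy)-4-[4-(benzyloxy)benzyl]phenyl}ethyl)-5-hydroxycyclohexane-1,3-dione (diastereomer mixture, not isolated) | O=C1CC(=O)C(C(=O)c2ccc(OCc3ccccc3)cc2)C(O)(CCc2ccc(Cc3ccc(OCc4ccccc4)cc3)c(OCc3ccccc3)c2)C1Cc1ccc(OCc2ccccc2)cc1 | intermediate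
21 | {3-[4-(benzyloxy)benzyl]-2-(2-{3-(benzyloxy)-4-[4-(benzyloxy)benzyl]phenyl}ethyl)-4,6-dihydroxyphenyl}[4-(benzyloxy)phenyl]methanone | Oc1cc(O)c(C(=O)c2ccc(OCc3ccccc3)cc2)c(CCc2ccc(Cc3ccc(OCc4ccccc4)cc3)c(OCc3ccccc3)c2)c1Cc1ccc(OCc2ccccc2)cc1 | intermediate
22 | {3-[4-(benzyloxy)benzyl]-2-(2-{3-(benzyloxy)-4-[4-(benzyloxy)benzyl]phenyl}ethyl)-6-hydroxy-4-methoxyphenyl}[4-(benzyloxy)phenyl]methanone | COc1cc(O)c(C(=O)c2ccc(OCc3ccccc3)cc2)c(CCc2ccc(Cc3ccc(OCc4ccccc4)cc3)c(OCc3ccccc3)c2)c1Cc1ccc(OCc2ccccc2)cc1 | intermediate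
23 | 2,4-bis[4-(benzyloxy)benzyl]-3-(2-{3-(benzyloxy)-4-[4-(benzyloxy)benzyl]phenyl}ethyl)-5-methoxyphenol | COc1cc(O)c(Cc2ccc(OCc3ccccc3)cc2)c(CCc2ccc(Cc3ccc(OCc4ccccc4)cc3)c(OCc3ccccc3)c2)c1Cc1ccc(OCc2ccccc2)cc1 | intermediate
24 | 2,4-bis(4-hydroxybenzyl)-3-{2-[3-hydroxy-4-(4-hydroxybenzyl)phenyl]ethyl}-5-methoxyphenol (CNP0207338.0) | COc1cc(O)c(Cc2ccc(O)cc2)c(CCc2ccc(Cc3ccc(O)cc3)c(O)c2)c1Cc1ccc(O)cc1 | target

**Step count**

Total step count: 13.
Longest linear sequence: 10 steps (steps 4 to 13, from 9 to 24).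

**Steps most likely to fail**

**Step 10 (key aldol fold).**
- Risk: closure through an enol oxygen followed by loss of water may outrun C-C bond formation. The a6-branched β-diketone may also fragment before the aldol has taken place.
- Fallback: it sets out from 6, 17 and 12 and comes back at 22. The aryl ketone is taken out of the chain and the a3 oxygen is tied into a dioxinone, so only one carbon nucleophile and one ketone acceptor remain.
- Commercial 2,2,6-trimethyl-4H-1,3-dioxin-4-one is deprotonated with LiN(iPr)2 (THF, −78 °C) and acylated with 6. This should give the keto-dioxinone 6-{4-[4-(benzyloxy)phenyl]-2-oxobutyl}-2,2-dimethyl-4H-1,3-dioxin-4-one F1.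
- Double deprotonation of F1 (LiN(iPr)2, 2.2 equiv) and acylation with 17 should give the diketo-dioxinone (±)-6-{3-[4-(benzyloxy)benzyl]-6-{3-(benzyloxy)-4-[4-(benzyloxy)benzyl]phenyl}-2,4-dioxohexyl}-2,2-dimethyl-4H-1,3-dioxin-4-one F2.
- Et3N in CH2Cl2 aromatises F2 through the same a4-a5 aldol. The product is the isopropylidene-protected resorcylate 6-[4-(benzyloxy)benzyl]-5-(2-{3-(benzyloxy)-4-[4-(benzyloxy)benzyl]phenyl}ethyl)-7-hydroxy-2,2-dimethyl-4H-1,3-benzodioxin-4-one F3.
- MeI/K2CO3 methylates its only free hydroxyl to give the 7-methoxy-2,2-dimethyl-4H-1,3-benzodioxin-4-one analogue F4.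
- Grignard reagent 12 then adds to the lactone carbonyl of F4. Collapse with loss of acetone should give 22 as its phenoxide, which shields the hindered ketone from a second addition.

**Step 9 (trianion acylation).**
- Risk: the third deprotonation at the substituted carbon may stay incomplete. Proton transfer from the α-CH2 of the amide to the very basic trianion may compete with addition. Base-induced loss of formaldehyde from the N-OMe group may consume the amide.
- Fallback: it sets out from 17 and 18 and comes back at 19. The acyl donor is replaced by an aldehyde, which is attacked far faster than it is enolised, and the oxidation level is restored afterwards.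
- iBu2AlH (THF, −78 °C) reduces 17 to 3-{3-(benzyloxy)-4-[4-(benzyloxy)benzyl]phenyl}propanal F5.
- Trianion 18 adds to F5 at −78 °C to give 1-[4-(benzyloxy)phenyl]-6-[4-(benzyloxy)benzyl]-9-{3-(benzyloxy)-4-[4-(benzyloxy)benzyl]phenyl}-7-hydroxynonane-1,3,5-trione F6 as a diastereomer mixture.
- Dess-Martin periodinane (1 equiv, NaHCO3, CH2Cl2, 0 °C) oxidises the carbinol to 19.

**Step 12 (ketone deoxygenation).**
- Risk: hydride transfer to the strongly stabilised hydroxycarbenium ion, flanked by two ortho groups, may be slow. Long exposure to acid may then cause migration or loss of the electron-rich benzyl groups.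
- Fallback: it sets out from 22 and comes back at 23. The deoxygenation is moved to basic medium and uses the neighbouring a3-OH as the handle.
- ClCO2Et/Et3N (THF, 0 °C) converts 22 into the mixed carbonate 2-[4-(benzyloxy)benzoyl]-4-[4-(benzyloxy)benzyl]-3-(2-{3-(benzyloxy)-4-[4-(benzyloxy)benzyl]phenyl}ethyl)-5-methoxyphenyl ethyl carbonate F7.
- NaBH4 in aqueous THF then takes the ketone down to the methylene group in one flask. The sequence is reduction, carbonate transfer to the benzylic oxygen, elimination and a second hydride addition, and it frees a3-OH again.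

**Further compounds**

F1 | step 10 | 6-{4-[4-(benzyloxy)phenyl]-2-oxobutyl}-2,2-dimethyl-4H-1,3-dioxin-4-one | CC1(C)OC(=O)C=C(CC(=O)CCc2ccc(OCc3ccccc3)cc2)O1
F2 | step 10 | (±)-6-{3-[4-(benzyloxy)benzyl]-6-{3-(benzyloxy)-4-[4-(benzyloxy)benzyl]phenyl}-2,4-dioxohexyl}-2,2-dimethyl-4H-1,3-dioxin-4-one | CC1(C)OC(=O)C=C(CC(=O)C(Cc2ccc(OCc3ccccc3)cc2)C(=O)CCc2ccc(Cc3ccc(OCc4ccccc4)cc3)c(OCc3ccccc3)c2)O1
F3 | step 10 | 6-[4-(benzyloxy)benzyl]-5-(2-{3-(benzyloxy)-4-[4-(benzyloxy)benzyl]phenyl}ethyl)-7-hydroxy-2,2-dimethyl-4H-1,3-benzodioxin-4-one | CC1(C)OC(=O)c2c(O1)cc(O)c(Cc3ccc(OCc4ccccc4)cc3)c2CCc2ccc(Cc3ccc(OCc4ccccc4)cc3)c(OCc3ccccc3)c2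
F4 | step 10 | 6-[4-(benzyloxy)benzyl]-5-(2-{3-(benzyloxy)-4-[4-(benzyloxy)benzyl]phenyl}ethyl)-7-methoxy-2,2-dimethyl-4H-1,3-benzodioxin-4-one | CC1(C)OC(=O)c2c(O1)cc(OC)c(Cc3ccc(OCc4ccccc4)cc3)c2CCc2ccc(Cc3ccc(OCc4ccccc4)cc3)c(OCc3ccccc3)c2
F5 | step 9 | 3-{3-(benzyloxy)-4-[4-(benzyloxy)benzyl]phenyl}propanal | O=CCCc1ccc(Cc2ccc(OCc3ccccc3)cc2)c(OCc2ccccc2)c1
F6 | step 9 | 1-[4-(benzyloxy)phenyl]-6-[4-(benzyloxy)benzyl]-9-{3-(benzyloxy)-4-[4-(benzyloxy)benzyl]phenyl}-7-hydroxynonane-1,3,5-trione (diastereomer mixture) | OC(CCc1ccc(Cc2ccc(OCc3ccccc3)cc2)c(OCc2ccccc2)c1)C(Cc1ccc(OCc2ccccc2)cc1)C(=O)CC(=O)CC(=O)c1ccc(OCc2ccccc2)cc1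
F7 | step 12 | 2-[4-(benzyloxy)benzoyl]-4-[4-(benzyloxy)benzyl]-3-(2-{3-(benzyloxy)-4-[4-(benzyloxy)benzyl]phenyl}ethyl)-5-methoxyphenyl ethyl carbonate | CCOC(=O)Oc1cc(OC)c(Cc2ccc(OCc3ccccc3)cc2)c(CCc2ccc(Cc3ccc(OCc4ccccc4)cc3)c(OCc3ccccc3)c2)c1C(=O)c1ccc(OCc2ccccc2)cc1
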